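**Retrosynthetic overview**
1. Feature: in the seven-membered ring (C1, C5, C6, C7, C8, C9, C10) the oxygen-bearing C6 lies between C7 and the C5–C1 edge shared with the five-membered ring. C7–C8(C14)=C9–C10 has the carbon pattern of a 2-substituted buta-1,3-diene, so C6 can be brought in as an alkoxycarbene carbon on a cyclopentene.
2. Endgame: free phenol ⇒ aryl silyl ether; C14 aldehyde ⇒ PMB-protected allylic alcohol; C6–O ester ⇒ Steglich coupling; 6α-OH ⇒ C6 ketone (O4-directed reduction); ketone ⇒ C5=C6 methyl enol ether.
3. Key disconnection: C1–C10 and C6–C7 (with a transient C6–C8 bond) ⇒ pentacarbonylchromium methoxy(cyclopentenyl)carbene + 2-(PMB-oxymethyl)butadiene, by carbene cyclopropanation followed by divinylcyclopropane Cope ring expansion.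
4. Carbene complex ⇒ acid chloride + Na2Cr(CO)5 ⇒ cyclopentene carbaldehyde ⇒ (S)-terpinen-4-ol (silylation, ozonolysis, aldol ring contraction); diene ⇒ 2-methyl-2-vinyloxirane.
5. Ring order: five-membered ring first (step 3), seven-membered ring second (step 9); the stereochemical relay runs C4 (chiral pool) → C1 → C5 → C6.

Key step: step 9

Remark on numbering: daucane numbering is used throughout, also for "future" atoms of monocyclic compounds. C1 is the quaternary ring-fusion carbon bearing methyl C15, followed by C2 and C3; C4 is the carbinol carbon bearing isopropyl; C5 is the ring-fusion CH; C6 is the acyloxy carbon; then C7, C8 (bears C14), C9 and C10. β is the face of C15.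
Remark on the starting material: commercial (S)-terpinen-4-ol is assumed to be enantiopure, and C4 is never touched afterwards.
Remark on protecting groups: O4 carries TBS, the largest silyl group that can realistically be placed on a tertiary carbinol flanked by isopropyl. C14 carries PMB and the phenol carries TBS, so that O4 can be freed with HF before the directed reduction while C14 stays masked until after the acylation.

**Step 1**
Reactants: 1 (S)-terpinen-4-ol
Product: 2 (S)-tert-butyl[(1-isopropyl-4-methylcyclohex-3-en-1-yl)oxy]dimethylsilane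
Conditions: TBSOTf, 2,6-lutidine, CH2Cl2, 0 °C → rt
Reagents that add atoms: tert-butyldimethylsilyl triflate, CC(C)(C)[Si](C)(C)OS(=O)(=O)C(F)(F)F
Why: Silylation of a hindered tertiary alcohol with the silyl triflate under 2,6-lutidine buffering is standard practice, touches neither the alkene nor C4, and installs the group that later has to shield the β face.

**Step 2**
Reactants: 2 O-TBS terpinen-4-ol
Product: 4 (S)-3-(tert-butyldimethylsilyloxy)-3-isopropyl-6-oxoheptanal, via secondary ozonide 3 (not isolated)
Conditions: O3, CH2Cl2, −78 °C; Me2S, −78 °C → rt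
Reagents that add atoms: ozone, [O-][O+]=O
Why: Ozonolysis (Criegee mechanism) of the only alkene with reductive work-up of the ozonide gives the 1,6-keto aldehyde, and the silyl ether and C4 are inert to ozone and Me2S.

**Step 3**
Reactants: 4 keto aldehyde
Product: 5 (R)-5-(tert-butyldimethylsilyloxy)-5-isopropyl-2-methylcyclopent-1-ene-1-carbaldehyde
Conditions: piperidine (0.3 equiv), AcOH (0.3 equiv), 4 Å MS, toluene, 50 °C
Reagents that add atoms: none
Why: Amine-salt-catalysed intramolecular aldol condensation: the enamine of the aldehyde (future C5) adds to the methyl ketone (future C1) in a 5-exo-trig closure helped by the gem-disubstituent effect of quaternary C4, dehydration gives the tetrasubstituted enal, and the catalytic buffered amine, apolar solvent and moderate temperature are chosen to hold back loss of the β-silyloxy group from the enamine.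

**Step 4**
Reactants: 5 cyclopentene carbaldehyde
Product: 6 (R)-5-(tert-butyldimethylsilyloxy)-5-isopropyl-2-methylcyclopent-1-ene-1-carboxylic acid
Conditions: NaClO2, NaH2PO4, 2-methyl-2-butene, t-BuOH/H2O, rt
Reagents that add atoms: sodium chlorite, [Na+].[O-]Cl=O
Why: Pinnick oxidation converts even hindered α,β-unsaturated aldehydes into acids under buffered conditions that leave the tetrasubstituted alkene and the silyl ether alone.

**Step 5**
Reactants: 6 cyclopentene carboxylic acid
Product: 7 (R)-5-(tert-butyldimethylsilyloxy)-5-isopropyl-2-methylcyclopent-1-ene-1-carbonyl chloride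
Conditions: 1-chloro-N,N,2-trimethylprop-1-en-1-amine, CH2Cl2, 0 °C → rt; concentrate, use crude
Reagents that add atoms: 1-chloro-N,N,2-trimethylprop-1-en-1-amine, CC(C)=C(Cl)N(C)C
Why: Acid chloride formation with the Ghosez reagent runs under neutral conditions without HCl, so that the acid-sensitive allylic tertiary silyl ether survives.

**Step 6**
Reactants: 7 acid chloride; 8 chromium hexacarbonyl
Product: 11 pentacarbonyl{methoxy[(R)-5-(tert-butyldimethylsilyloxy)-5-isopropyl-2-methylcyclopent-1-en-1-yl]carbene}chromium, via disodium pentacarbonylchromate 9 (not isolated), via sodium acylchromate 10 (not isolated)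
Conditions: 8, NaC10H8 (2.1 equiv), THF, −78 → 0 °C; 7, −78 → 0 °C; evaporate; Me3OBF4, CH2Cl2, 0 °C
Reagents that add atoms: trimethyloxonium tetrafluoroborate, C[O+](C)C.F[B-](F)(F)F
Why: Acylate route to Fischer carbene complexes: the strongly nucleophilic pentacarbonylchromate dianion is acylated at chromium by the acid chloride and the acylate oxygen is methylated by the Meerwein salt, which avoids a 2-lithioallyl silyl ether and its possible O-to-C silyl shift.

**Step 7**
Reactants: 12 2-methyl-2-vinyloxirane
Product: 13 2-methylenebut-3-en-1-ol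
Conditions: LiN(i-Pr)2, Et2O, −78 °C → rt; H2O
Reagents that add atoms: none
Why: Base-induced isomerisation of an epoxide to an allylic alcohol: the hindered amide removes a methyl proton and the C–O bond at the quaternary allylic carbon opens in a β-elimination, which gives the 2-substituted diene and destroys the only stereocentre.

**Step 8**
Reactants: 13 2-methylenebut-3-en-1-ol
Product: 14 2-[(4-methoxybenzyloxy)methyl]buta-1,3-diene
Conditions: NaH, PMBCl, Bu4NI (cat.), THF/DMF, 0 °C → rt
Reagents that add atoms: 4-methoxybenzyl chloride, COc1ccc(CCl)cc1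
Why: Williamson ether synthesis on a primary allylic alkoxide with a reactive benzylic chloride, run cold enough to avoid dimerisation of the diene.

**Step 9**
Reactants: 11 carbene complex; 14 PMB-protected diene
Product: 16 (1R,4R)-6-methoxy-4β-(tert-butyldimethylsilyloxy)-14-(4-methoxybenzyloxy)dauca-5,8-diene (C15 β; isopropyl α), via cis-divinylcyclopropane 15 (not isolated)
Conditions: 14 (5 equiv), BHT (cat.), 1,4-dioxane, sealed tube, Ar, 100 °C; then toluene, 130 °C if 15 persists; air, daylight, Et2O, Celite
Reagents that add atoms: none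
Why: Loss of one CO at 100 °C opens a site on chromium for the diene; the electrophilic carbene carbon C6 bonds to C7, the free terminus of the 1,1-disubstituted alkene, because the charge that builds up at C8 is tertiary and allylic (chromium-bound η3-allyl), and reductive elimination closes C6–C8, so that the three-membered ring of 15 forms by formal [2+1] carbene transfer with release of the carbonylchromium fragment. The seven-membered ring then closes by [3,3]-sigmatropic ring expansion of the cis-divinylcyclopropane through its boat transition state: C1–C10 forms, C6–C8 breaks, and the C5=C6 enol ether and the C8=C9 alkene carrying C14 are left. The closest known reaction type is the formal [3+4] annulation of alkenyl(alkoxy)carbene chromium complexes with 1,3-dienes (2-silyloxy, 2-amino and electronically neutral dienes) by the same cyclopropanation/Cope sequence; new here are only the β,β-disubstituted alkenyl group, the flanking quaternary C4 and the quaternary centre created in the Cope step. C1 is the only new stereocentre that survives, and it is fixed by the configuration of C6 and C8 in 15: in the twisted ground state of 11 the Cr(CO)5 group, by far the largest substituent on C6, should sit on the α face, away from the TBS group that lies over the β face in its rotamer anti to isopropyl, and the diene should enter from the C1 side of the carbene plane rather than from the quaternary C4 side, so that C8 ends under the α face and C10 reaches C1 cis to isopropyl (C15 β). A cyclopropane with trans alkenyl groups or with the other ring configuration can still be drained through the lowest Cope transition state at 130 °C, since the C6–C8 bond, flanked by methoxy and two alkenyl groups, should undergo reversible homolysis. The step needs site selectivity for the substituted alkene of 14 (electronically favoured, sterically opposed), carbene transfer instead of Diels–Alder addition (secured by the tetrasubstituted C5=C1 bond) and the facial selectivity just described, which is the least secure point of the route.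

**Step 10**
Reactants: 16 bicyclic enol ether
Product: 17 4β-(tert-butyldimethylsilyloxy)-14-(4-methoxybenzyloxy)-5αH-dauc-8-en-6-one (trans-fused)
Conditions: AcOH/NaOAc buffer (pH ≈ 4.5, 2 M), THF/H2O, rt → 40 °C
Reagents that add atoms: water, O
Why: Enol ether hydrolysis under general-acid catalysis: the concentrated acetate buffer protonates C5 (the rate-limiting, buffer-catalysed event) while the hydronium concentration stays too low to ionise the weakly basic, shielded allylic O4 silyl ether, and the proton should arrive on the α face, opposite OTBS and C15, to give the trans-fused 5αH ketone.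

**Step 11**
Reactants: 17 silyloxy ketone
Product: 18 4β-hydroxy-14-(4-methoxybenzyloxy)-5αH-dauc-8-en-6-one
Conditions: 48% aq HF, MeCN, 0 °C → rt
Reagents that add atoms: none
Why: Fluoride-driven Si–O cleavage with aqueous HF spares the PMB ether, the alkene and the ketone, avoids the basic media in which a β-hydroxy ketone could undergo retro-aldol cleavage, and lets any 5βH epimer drift by acid-catalysed enolisation to the trans-fused isomer, which keeps C6 away from isopropyl and gains an O4–H···O=C6 hydrogen bond.

**Step 12**
Reactants: 18 β-hydroxy ketone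
Product: 19 14-(4-methoxybenzyloxy)-5αH-dauc-8-ene-4β,6α-diol
Conditions: Me4NBH(OAc)3, MeCN/AcOH, −20 °C → rt
Reagents that add atoms: none
Why: Evans–Saksena hydroxyl-directed reduction: ligand exchange binds the borohydride to the β-oriented O4 and hydride is delivered intramolecularly to the β face of C6=O through a chair-like six-membered transition state, which sets the 6α-alcohol (4,6-anti).

**Step 13**
Reactants: 20 4-hydroxybenzoic acid
Product: 22 4-(tert-butyldimethylsilyloxy)benzoic acid, via bis-silylated hydroxy acid 21 (not isolated)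
Conditions: TBSCl (2.3 equiv), imidazole, DMF, rt; then AcOH/THF/H2O, rt
Reagents that add atoms: tert-butyldimethylsilyl chloride, CC(C)(C)[Si](C)(C)Cl
Why: Exhaustive silylation followed by selective hydrolysis of the far more labile silyl ester is the standard protection of a phenolic acid.

**Step 14**
Reactants: 19 4β,6α-diol; 22 4-(tert-butyldimethylsilyloxy)benzoic acid
Product: 23 6α-[4-(tert-butyldimethylsilyloxy)benzoyloxy]-14-(4-methoxybenzyloxy)-5αH-dauc-8-en-4β-ol
Conditions: DCC, DMAP, CH2Cl2, 0 °C → rt
Reagents that add atoms: none
Why: Steglich esterification acylates the only secondary alcohol, the tertiary O4–H being inert under carbodiimide/DMAP conditions, and leaves all four stereocentres untouched.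

**Step 15**
Reactants: 23 PMB-protected ester
Product: 24 6α-[4-(tert-butyldimethylsilyloxy)benzoyloxy]-5αH-dauc-8-ene-4β,14-diol
Conditions: DDQ, CH2Cl2/pH 7 buffer, 0 °C → rt
Reagents that add atoms: none
Why: Oxidative PMB cleavage (hydride abstraction from the electron-rich benzylic position by DDQ, then hydrolysis of the oxocarbenium ion) spares the electron-poor silyloxybenzoate, the alkene and the tertiary alcohol.

**Step 16**
Reactants: 24 allylic alcohol
Product: 25 6α-[4-(tert-butyldimethylsilyloxy)benzoyloxy]-4β-hydroxy-5αH-dauc-8-en-14-al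
Conditions: MnO2, CH2Cl2, rt
Reagents that add atoms: none
Why: MnO2 oxidises the primary allylic alcohol selectively and stops at the enal, and the tertiary alcohol cannot be oxidised.

**Step 17**
Reactants: 25 silyl-protected enal ester
Product: 26 (3R,3aS,4S,8aR)-6-formyl-3-hydroxy-3-isopropyl-8a-methyl-1,2,3,3a,4,5,8,8a-octahydroazulen-4-yl 4-hydroxybenzoate (target)
Conditions: Bu4NF, AcOH (1:1), THF, 0 °C
Reagents that add atoms: none
Why: Buffered fluoride cleaves the aryl silyl ether rapidly because phenoxide is a good leaving group on silicon, and the acetic acid keeps the medium neutral so that the benzoate, the enal and the tertiary alcohol survive.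

**Compound list**
1 | (S)-terpinen-4-ol | CC1=CC[C@](O)(C(C)C)CC1 | starting material
2 | (S)-O-TBS terpinen-4-ol | CC1=CC[C@](O[Si](C)(C)C(C)(C)C)(C(C)C)CC1 | intermediate
3 | secondary ozonide of 2 (1,2,4-trioxolane across the former alkene, either bridge orientation) | CC12CC[C@@](O[Si](C)(C)C(C)(C)C)(C(C)C)CC(OO1)O2 | intermediate
4 | (S)-3-(tert-butyldimethylsilyloxy)-3-isopropyl-6-oxoheptanal | O=CC[C@](O[Si](C)(C)C(C)(C)C)(C(C)C)CCC(C)=O | intermediate
5 | (R)-5-(tert-butyldimethylsilyloxy)-5-isopropyl-2-methylcyclopent-1-ene-1-carbaldehyde | O=CC1=C(C)CC[C@@]1(O[Si](C)(C)C(C)(C)C)C(C)C | intermediate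
6 | (R)-5-(tert-butyldimethylsilyloxy)-5-isopropyl-2-methylcyclopent-1-ene-1-carboxylic acid | OC(=O)C1=C(C)CC[C@@]1(O[Si](C)(C)C(C)(C)C)C(C)C | intermediate
7 | (R)-5-(tert-butyldimethylsilyloxy)-5-isopropyl-2-methylcyclopent-1-ene-1-carbonyl chloride | ClC(=O)C1=C(C)CC[C@@]1(O[Si](C)(C)C(C)(C)C)C(C)C | intermediate
8 | chromium hexacarbonyl | O=C=[Cr](=C=O)(=C=O)(=C=O)(=C=O)=C=O | starting material
9 | disodium pentacarbonylchromate | [Na+].[Na+].O=C=[Cr-2](=C=O)(=C=O)(=C=O)=C=O | intermediate
10 | sodium pentacarbonyl(cyclopentenylcarbonyl)chromate | [Na+].[O-]C(=[Cr](=C=O)(=C=O)(=C=O)(=C=O)=C=O)C1=C(C)CC[C@@]1(O[Si](C)(C)C(C)(C)C)C(C)C | intermediate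
11 | pentacarbonyl[methoxy(cyclopentenyl)carbene]chromium, O4-TBS | COC(=[Cr](=C=O)(=C=O)(=C=O)(=C=O)=C=O)C1=C(C)CC[C@@]1(O[Si](C)(C)C(C)(C)C)C(C)C | intermediate
12 | 2-methyl-2-vinyloxirane | CC1(C=C)CO1 | starting material
13 | 2-methylenebut-3-en-1-ol | C=CC(=C)CO | intermediate
14 | 2-[(4-methoxybenzyloxy)methyl]buta-1,3-diene | C=CC(=C)COCc1ccc(OC)cc1 | intermediate
15 | cis-divinylcyclopropane (cyclopentenyl on C6 and vinyl on C8 cis; C8 under the α face of the cyclopentene) | CO[C@@]1(C2=C(C)CC[C@@]2(O[Si](C)(C)C(C)(C)C)C(C)C)C[C@]1(COCc3ccc(OC)cc3)C=C | intermediate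
16 | bicyclic cycloheptadiene (C5=C6 methyl enol ether, C8=C9) | COC1=C2[C@](O[Si](C)(C)C(C)(C)C)(C(C)C)CC[C@]2(C)CC=C(COCc3ccc(OC)cc3)C1 | intermediate
17 | trans-fused C6 ketone, O4-TBS, O14-PMB | CC(C)[C@]1(O[Si](C)(C)C(C)(C)C)CC[C@]2(C)CC=C(COCc3ccc(OC)cc3)CC(=O)[C@H]21 | intermediate
18 | 4β-hydroxy C6 ketone, O14-PMB | CC(C)[C@]1(O)CC[C@]2(C)CC=C(COCc3ccc(OC)cc3)CC(=O)[C@H]21 | intermediate
19 | 4β,6α-diol, O14-PMB | CC(C)[C@]1(O)CC[C@]2(C)CC=C(COCc3ccc(OC)cc3)C[C@H](O)[C@H]21 | intermediate
20 | 4-hydroxybenzoic acid | OC(=O)c1ccc(O)cc1 | starting material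
21 | tert-butyldimethylsilyl 4-(tert-butyldimethylsilyloxy)benzoate | CC(C)(C)[Si](C)(C)OC(=O)c1ccc(O[Si](C)(C)C(C)(C)C)cc1 | intermediate
22 | 4-(tert-butyldimethylsilyloxy)benzoic acid | OC(=O)c1ccc(O[Si](C)(C)C(C)(C)C)cc1 | intermediate
23 | 6α-ester, O14-PMB, phenol TBS | CC(C)[C@]1(O)CC[C@]2(C)CC=C(COCc3ccc(OC)cc3)C[C@H](OC(=O)c3ccc(O[Si](C)(C)C(C)(C)C)cc3)[C@H]21 | intermediate
24 | 6α-ester, free C14 allylic alcohol | CC(C)[C@]1(O)CC[C@]2(C)CC=C(CO)C[C@H](OC(=O)c3ccc(O[Si](C)(C)C(C)(C)C)cc3)[C@H]21 | intermediate
25 | 6α-ester, C14 enal, phenol TBS | CC(C)[C@]1(O)CC[C@]2(C)CC=C(C=O)C[C@H](OC(=O)c3ccc(O[Si](C)(C)C(C)(C)C)cc3)[C@H]21 | intermediate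
26 | CNP0267880.1 | CC(C)[C@]1(O)CC[C@]2(C)CC=C(C=O)C[C@H](OC(=O)c3ccc(O)cc3)[C@H]21 | target

**Step count**
- Total step count: 17.
- Longest linear sequence: 14 (steps 1–6, 9–12, 14–17).

**Three steps most likely to fail**

1. **Step 9.**
   - What may go wrong:
     - Capture of the diene may be slow at a carbene carbon flanked by a tetrasubstituted alkene and a quaternary carbon, so that thermal decay of the complex wins.
     - Carbene transfer may go to the less hindered vinyl group of the diene, which would put C14 on C9.
     - Facial selectivity at C1 may be poor.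
   - Fallback (sets out from 11, returns at 16): the unactivated diene is replaced by the electron-rich diene class for which this annulation is best established, and the C8–C14 bond is made afterwards by cross-coupling. Methyl vinyl ketone is silylated (TBSOTf, Et3N) to 2-(tert-butyldimethylsilyloxy)buta-1,3-diene F1. With 11 (THF, 50–80 °C) the enol-ether alkene is the only nucleophilic site, so C6–C7 bond formation and the Cope ring expansion should give the bicyclic bis(enol ether) F2 at lower temperature, which should also sharpen the facial discrimination. CsF and PhNTf2 in DME convert the C8 silyl enol ether, with the C8=C9 position retained, into the enol triflate F3. Stille coupling with Bu3SnCH2OH (Pd(PPh3)4, LiCl, dioxane) gives the C14 allylic alcohol F4, and NaH/PMBCl gives 16.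

2. **Step 10.**
   - What may go wrong:
     - Acid may ionise the allylic C4–O bond, pushed by the C6 methoxy group (a Stork–Danheiser-type collapse), which would erase C4.
     - C5 may be protonated from the wrong face.
   - Fallback (sets out from 16, returns at 18): the collapse is accepted, and C4 and C5 are rebuilt under the control of C1. Treatment with 1 M HCl in THF converts 16 deliberately into the C4=C5 enone F5. Luche reduction (NaBH4, CeCl3·7H2O, MeOH), with hydride expected from the α face opposite C15, gives the 6β-allylic alcohol F6. Hydroxyl-directed epoxidation (VO(acac)2, t-BuOOH) places the oxirane on the β face and prefers the allylic tetrasubstituted alkene over C8=C9, which gives the 4β,5β-epoxy alcohol F7. Dess–Martin oxidation gives the epoxy ketone F8. SmI2 (THF/MeOH, −90 °C) then cleaves the C5–O bond next to the carbonyl group and gives 18 after protonation of the enolate.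

3. **Step 6.**
   - What may go wrong:
     - The dianion may transfer an electron to the conjugated acid chloride instead of being acylated.
     - Acylation may be slow at a carbonyl group flanked on both sides.
     - The complex may decompose during methylation.
   - Fallback (sets out from 6, returns at 11): the classical organolithium route to Fischer carbene complexes is used, with the vinyl anion obtained by degradation of the acid. (PhO)2P(O)N3 and Et3N give the acyl azide F9, and Curtius rearrangement in toluene at 80 °C gives the vinyl isocyanate F10. Aqueous HCl in THF hydrolyses it to the α-silyloxy cyclopentanone F11, whose epimers at the methyl-bearing carbon are of no consequence. KN(SiMe3)2 and PhNTf2 give the enol triflate F12, since only one position can be enolised. (Me3Sn)2 with Pd(PPh3)4 and LiCl gives the vinylstannane F13. MeLi at −78 °C gives the vinyllithium F14, which is kept cold to prevent O-to-C silyl migration and is added to 8 to give the lithium acylchromate F15. Me3OBF4 then gives 11.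

**Further compounds**
F1 | step 9 | 2-(tert-butyldimethylsilyloxy)buta-1,3-diene | C=CC(=C)O[Si](C)(C)C(C)(C)C
F2 | step 9 | bicyclic bis(enol ether), C6 OMe and C8 OTBS | COC1=C2[C@](O[Si](C)(C)C(C)(C)C)(C(C)C)CC[C@]2(C)CC=C(O[Si](C)(C)C(C)(C)C)C1
F3 | step 9 | C8 enol triflate | COC1=C2[C@](O[Si](C)(C)C(C)(C)C)(C(C)C)CC[C@]2(C)CC=C(OS(=O)(=O)C(F)(F)F)C1
F4 | step 9 | C14 allylic alcohol of the enol ether | COC1=C2[C@](O[Si](C)(C)C(C)(C)C)(C(C)C)CC[C@]2(C)CC=C(CO)C1
F5 | step 10 | C4=C5 enone (14-PMB-oxydauca-4,8-dien-6-one) | CC(C)C1=C2C(=O)CC(COCc3ccc(OC)cc3)=CC[C@@]2(C)CC1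
F6 | step 10 | 6β-allylic alcohol | CC(C)C1=C2[C@H](O)CC(COCc3ccc(OC)cc3)=CC[C@@]2(C)CC1
F7 | step 10 | 4β,5β-epoxy-6β-alcohol | CC(C)[C@]12CC[C@]3(C)CC=C(COCc4ccc(OC)cc4)C[C@@H](O)[C@]13O2
F8 | step 10 | 4β,5β-epoxy ketone | CC(C)[C@]12CC[C@]3(C)CC=C(COCc4ccc(OC)cc4)CC(=O)[C@]13O2
F9 | step 6 | acyl azide of 6 | [N-]=[N+]=NC(=O)C1=C(C)CC[C@@]1(O[Si](C)(C)C(C)(C)C)C(C)C
F10 | step 6 | vinyl isocyanate | O=C=NC1=C(C)CC[C@@]1(O[Si](C)(C)C(C)(C)C)C(C)C
F11 | step 6 | 2-(tert-butyldimethylsilyloxy)-2-isopropyl-5-methylcyclopentanone | O=C1C(C)CC[C@@]1(O[Si](C)(C)C(C)(C)C)C(C)C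
F12 | step 6 | cyclopentenyl triflate | O=S(=O)(OC1=C(C)CC[C@@]1(O[Si](C)(C)C(C)(C)C)C(C)C)C(F)(F)F
F13 | step 6 | cyclopentenyl trimethylstannane | C[Sn](C)(C)C1=C(C)CC[C@@]1(O[Si](C)(C)C(C)(C)C)C(C)C
F14 | step 6 | cyclopentenyllithium | [Li]C1=C(C)CC[C@@]1(O[Si](C)(C)C(C)(C)C)C(C)C
F15 | step 6 | lithium pentacarbonyl(cyclopentenylcarbonyl)chromate | [Li+].[O-]C(=[Cr](=C=O)(=C=O)(=C=O)(=C=O)=C=O)C1=C(C)CC[C@@]1(O[Si](C)(C)C(C)(C)C)C(C)C
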